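**Strategy.** Ring A is disconnected at C1–C2 (C1: cage carbon carrying CH2OAc; C2: the ring A methylene). Its precursor is an achiral triketone, a 2,2-disubstituted cyclopentane-1,3-dione whose ring carbons become C6, C1, C9, C10 and C11. An (R)-proline-catalysed Hajos–Parrish aldol condensation joins the side-chain methyl carbon (C2) to one of the two enantiotopic ring carbonyls (C1, not C11): one operation closes ring A and sets the quaternary bridgehead C6, the only stereocentre made by catalysis. The step exploits the latent mirror symmetry about C6 of the five-membered ring C6–C1–C9–C10–C11. All other stereocentres are relayed from C6; a sulfone-based Michael-initiated ring closure later builds the cyclopropane.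

Key step: step 5

Numbering (target locants, used for every compound): ring A is C1 (quaternary, bears CH2OAc)–C2 (CH2)–C3 (CHOH)–C4 (CHOAc)–C5 (CMe2)–C6 (quaternary bridgehead). The cage is completed by C7 (CH2 on C6), the cyclopropane carbons C8 (bonded to C7), C9 (bonded to C1) and C10 (bears CH3), and C11 (CHOAc, between C6 and C10).

Assumption: the sense of induction of the proline aldol follows the Hajos–Parrish precedent ((S)-proline gives the (S)-methyl series), which calls for (R)-proline here.

Remark: C4 is carried as an epimer mixture from step 6 to step 10 and is set in step 11; the SMILES of 10–16 leave it open. C10 in 12 and 13, C8 in 15 and the ozonide carbon in 18 are likewise left open.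

**Step 1**
Reactants: 1 cyclopentane-1,3-dione; 2 phenyl vinyl sulfone
Product: 3 2-[2-(phenylsulfonyl)ethyl]cyclopentane-1,3-dione
Conditions: Et3N (0.2 equiv), MeOH, 25 to 50 °C, 1.5 equiv of 1
Reagents that add atoms: none
Why: Base-catalysed Michael addition of the acidic cyclic 1,3-dione to the vinyl sulfone should give the C-alkylated dione, the excess of 1 limiting double addition.

**Step 2**
Reactants: 3 2-[2-(phenylsulfonyl)ethyl]cyclopentane-1,3-dione; 4 4-methylpent-3-en-2-ol (racemic)
Product: 5 3-[(4-methylpent-3-en-2-yl)oxy]-2-[2-(phenylsulfonyl)ethyl]cyclopent-2-en-1-one (racemic)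
Conditions: PPh3, diisopropyl azodicarboxylate, THF, 0 to 25 °C
Reagents that add atoms: none
Why: Mitsunobu O-alkylation of the enolic 2-substituted 1,3-dione should give the vinylogous ester needed for a [3,3] shift; its carbinol stereocentre is racemic and is destroyed in step 3.

**Step 3**
Reactants: 5 3-[(4-methylpent-3-en-2-yl)oxy]-2-[2-(phenylsulfonyl)ethyl]cyclopent-2-en-1-one
Product: 6 2-[(3E)-2-methylpent-3-en-2-yl]-2-[2-(phenylsulfonyl)ethyl]cyclopentane-1,3-dione (achiral)
Conditions: xylene, 140 °C, sealed tube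
Reagents that add atoms: none
Why: Claisen rearrangement of the 3-allyloxy-enone through a chair transition state should join C6 to C5 (two adjacent quaternary carbons) and give the E alkene; no stereocentre remains.

**Step 4**
Reactants: 6 2-[(3E)-2-methylpent-3-en-2-yl]-2-[2-(phenylsulfonyl)ethyl]cyclopentane-1,3-dione
Product: 7 2-(2-methyl-4-oxopentan-2-yl)-2-[2-(phenylsulfonyl)ethyl]cyclopentane-1,3-dione (achiral triketone)
Conditions: Pd(OAc)2 (5 mol%), 1,4-benzoquinone, aq. HBF4, MeCN/DMA/H2O, 25 °C
Reagents that add atoms: water, SMILES: O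
Why: Wacker-type oxidation of the internal alkene should place the carbonyl at C3, the alkene carbon remote from the neopentyl centre and from the electron-withdrawing dione.

**Step 5**
Reactants: 7 2-(2-methyl-4-oxopentan-2-yl)-2-[2-(phenylsulfonyl)ethyl]cyclopentane-1,3-dione
Product: 9 (7aR)-7,7-dimethyl-7a-[2-(phenylsulfonyl)ethyl]-2,3,7,7a-tetrahydro-1H-indene-1,5(6H)-dione (ring A enone C3(=O)–C2=C1; C11 ketone), via cis-fused ketol 8 (not isolated)
Conditions: (R)-proline (30 mol%), DMF, 25 °C; then TsOH·H2O (cat.), toluene, 80 °C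
Reagents that add atoms: none
Why: (R)-Proline should condense with the methyl ketone C3 to the terminal enamine, whose carbon C2 adds to one of the two enantiotopic ring carbonyls (C1) in a carboxylic acid-assisted chair transition state; hydrolysis gives ketol 8 and acid dehydrates it to enone 9. The closest known reaction is the Hajos–Parrish–Eder–Sauer–Wiechert aldol condensation. Ring A is closed in a 6-(enolendo)-exo-trig aldol mode. The new stereocentre C6 is set by the catalyst through enantiotopic-group selection, and the transient C1 carbinol of 8 (cis ring fusion, substrate control) is erased on dehydration. The step needs selection between two carbonyls that only the catalyst can tell apart, secured by the mirror symmetry of the 2,2-disubstituted dione, and enamine formation at C2 instead of C4, secured because C4 is neopentyl and would close a four-membered ring.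

**Step 6**
Reactants: 9 (7aR)-7,7-dimethyl-7a-[2-(phenylsulfonyl)ethyl]-2,3,7,7a-tetrahydro-1H-indene-1,5(6H)-dione
Product: 10 C4-benzoyloxy derivative of 9 (benzoate on the α′ carbon of the enone; C4 epimers)
Conditions: Mn(OAc)3·2H2O (2.5 equiv), PhCO2H, benzene, reflux (Dean–Stark)
Reagents that add atoms: benzoic acid, SMILES: O=C(O)c1ccccc1
Why: α′-Acyloxylation of an enone by manganese triacetate in the presence of a carboxylic acid should oxidise only C4, the single α′ position (C5 is quaternary); the C4 configuration is left open and corrected in step 11.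

**Step 7**
Reactants: 10 C4-benzoyloxy enedione
Product: 11 C1-vinyl cis-hydrindanone in which the ring A ketone is masked as its C2=C3 triethylsilyl enol ether (vinyl cis to the C6 side chain; C4 epimers)
Conditions: CH2=CHMgBr (slow addition), CuBr·SMe2 (10 mol%), Et3SiCl, HMPA, THF, −78 °C; Et3N
Reagents that add atoms: vinylmagnesium bromide, SMILES: C=C[Mg]Br; chlorotriethylsilane, SMILES: CC[Si](Cl)(CC)CC
Why: Copper-catalysed conjugate addition with silyl chloride trapping (Nakamura–Kuwajima conditions) should create the quaternary C1 with the vinyl group cis to the C6 side chain, because only the cis-fused hydrindane is accessible (substrate control).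

**Step 8**
Reactants: 11 C1-vinyl silyl enol ether
Product: 12 C10-methyl ketone (C10 epimers)
Conditions: LiN(iPr)2 (1.05 equiv), THF, −78 °C; MeI
Reagents that add atoms: iodomethane, SMILES: CI
Why: Kinetic enolate alkylation should occur at C10, the only enolisable position left (C6 is quaternary and the ring A ketone is masked); the C10 configuration is irrelevant because C10 becomes sp2 in step 9.

**Step 9**
Reactants: 12 C10-methyl ketone
Product: 14 2-methylcyclopentenone (C9=C10 enone conjugated to the C11 ketone), via α-phenylselanyl ketone 13 (not isolated)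
Conditions: LiN(iPr)2, THF, −78 °C; PhSeBr (1.05 equiv); then 30% H2O2, pyridine, CH2Cl2, 0 to 25 °C
Reagents that add atoms: none
Why: Selenenylation of the lithium enolate (far more nucleophilic than the silyl enol ether or the vinyl group) and selenoxide syn-elimination toward the ring C9–H should give the endocyclic enone.

**Step 10**
Reactants: 14 2-methylcyclopentenone bearing the phenylsulfonylethyl chain
Product: 16 tetracyclic C11 ketone (cage complete; C2=C3 silyl enol ether; C4 benzoate; C1 vinyl), via lithium enolate 15 (not isolated)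
Conditions: LiN(iPr)2 (1.2 equiv), THF, −78 °C; then HMPA, −78 to 40 °C
Reagents that add atoms: none
Why: In this Michael-initiated ring closure the α-sulfonyl carbanion C8 should add 5-exo-trig to the enone β-carbon C9 on the face of its own tether (cis to C7), and the C10 enolate then displaces sulfinate at C8 (3-exo-tet 1,3-elimination); C8, C9 and C10 are fixed by the tether (substrate control).

**Step 11**
Reactants: 16 tetracyclic silyl enol ether
Product: 17 tetracyclic C3,C11-diketone (C4 benzoate equatorial and cis to the C1 vinyl group)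
Conditions: AcOH, KOAc, 100 °C
Reagents that add atoms: none
Why: Acidolysis of the silyl enol ether frees the C3 ketone, and acetate-buffered enolisation should equilibrate the α-acyloxy ketone to the equatorial C4 epimer, the axial one being destabilised by a 1,3-diaxial contact with the cage carbon C11 (as in the epimerisation of axial 2-acetoxy-3-keto steroids).

**Step 12**
Reactants: 17 tetracyclic diketone
Product: 20 tetraol (C1–CH2OH; C3-OH axial; C4-OH equatorial; C11-OH pointing toward C1), via ozonide 18 (not isolated), via aldehyde 19 (not isolated)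
Conditions: O3, CH2Cl2, −78 °C; Me2S, to 25 °C; concentrate; then LiAlH4, THF, 0 to 25 °C
Reagents that add atoms: ozone, SMILES: [O-][O+]=O
Why: Ozonolysis of the only alkene and global hydride reduction should give the tetraol; the C3 ketone is shielded on one face by two syn-axial carbons (the C1 substituent and a C5 methyl), so hydride enters equatorially and gives the axial C3 alcohol as with steroidal 11-ketones. C11 is attacked from the open C7 side, and its configuration is corrected in step 14.

**Step 13**
Reactants: 20 tetraol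
Product: 21 diacetate (C1–CH2OAc and C4-OAc; C3-OH and C11-OH free)
Conditions: Ac2O (2.5 equiv), pyridine, 0 to 25 °C
Reagents that add atoms: acetic anhydride, SMILES: CC(=O)OC(C)=O
Why: Sterically controlled acetylation should esterify the primary and the equatorial C4 hydroxyl only, because the C3-OH is flanked by two syn-axial carbons and the C11-OH is buried under ring A.

**Step 14**
Reactants: 21 diacetate diol
Product: 22 target CNP0111873.1
Conditions: AcOH, CF3SO3H (2 mol%), 25 °C
Reagents that add atoms: acetic acid, SMILES: CC(=O)O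
Why: Acid-catalysed SN1 acetolysis of the cyclopropylcarbinyl alcohol should ionise only C11 (cation stabilised by the C8–C9–C10 cyclopropane) and capture acetic acid on the open face anti to C2, which places the acetate syn to C7; the step is stereoconvergent for both C11 epimers and the C3-OH cannot ionise.

**Compound list**

1 | cyclopentane-1,3-dione | O=C1CCC(=O)C1 | starting material
2 | phenyl vinyl sulfone | C=CS(=O)(=O)c1ccccc1 | starting material
3 | 2-[2-(phenylsulfonyl)ethyl]cyclopentane-1,3-dione | O=C1CCC(=O)C1CCS(=O)(=O)c1ccccc1 | intermediate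
4 | 4-methylpent-3-en-2-ol (racemic) | CC(O)C=C(C)C | starting material
5 | 3-[(4-methylpent-3-en-2-yl)oxy]-2-[2-(phenylsulfonyl)ethyl]cyclopent-2-en-1-one (racemic) | O=C1CCC(OC(C)C=C(C)C)=C1CCS(=O)(=O)c1ccccc1 | intermediate
6 | 2-[(3E)-2-methylpent-3-en-2-yl]-2-[2-(phenylsulfonyl)ethyl]cyclopentane-1,3-dione | O=C1CCC(=O)C1(CCS(=O)(=O)c1ccccc1)C(C)(C)/C=C/C | intermediate
7 | 2-(2-methyl-4-oxopentan-2-yl)-2-[2-(phenylsulfonyl)ethyl]cyclopentane-1,3-dione | O=C1CCC(=O)C1(CCS(=O)(=O)c1ccccc1)C(C)(C)CC(C)=O | intermediate
8 | cis-fused ketol: 3a-hydroxy-7,7-dimethyl-7a-[2-(phenylsulfonyl)ethyl]hexahydro-1H-indene-1,5-dione, OH cis to the sulfonylethyl chain | O=C1C[C@]2(O)CCC(=O)[C@]2(CCS(=O)(=O)c2ccccc2)C(C)(C)C1 | intermediate (not isolated)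
9 | (7aR)-7,7-dimethyl-7a-[2-(phenylsulfonyl)ethyl]-2,3,7,7a-tetrahydro-1H-indene-1,5(6H)-dione | O=C1C=C2CCC(=O)[C@]2(CCS(=O)(=O)c2ccccc2)C(C)(C)C1 | intermediate
10 | C4-benzoate of 9 (indene position 6; C4 epimers) | O=C1C=C2CCC(=O)[C@]2(CCS(=O)(=O)c2ccccc2)C(C)(C)C1OC(=O)c1ccccc1 | intermediate
11 | cis-hydrindanone: C1 vinyl cis to the C6 sulfonylethyl chain, C2=C3 triethylsilyl enol ether, C4 benzoate, C11 ketone | C=C[C@@]12CCC(=O)[C@]1(CCS(=O)(=O)c1ccccc1)C(C)(C)C(OC(=O)c1ccccc1)C(O[Si](CC)(CC)CC)=C2 | intermediate
12 | C10-methyl derivative of 11 (C10 epimers) | C=C[C@@]12CC(C)C(=O)[C@]1(CCS(=O)(=O)c1ccccc1)C(C)(C)C(OC(=O)c1ccccc1)C(O[Si](CC)(CC)CC)=C2 | intermediate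
13 | C10-methyl-C10-phenylselanyl ketone | C=C[C@@]12CC(C)([Se]c3ccccc3)C(=O)[C@]1(CCS(=O)(=O)c1ccccc1)C(C)(C)C(OC(=O)c1ccccc1)C(O[Si](CC)(CC)CC)=C2 | intermediate (not isolated)
14 | C9=C10 enone (2-methylcyclopentenone) derived from 12 | C=C[C@@]12C=C(C)C(=O)[C@]1(CCS(=O)(=O)c1ccccc1)C(C)(C)C(OC(=O)c1ccccc1)C(O[Si](CC)(CC)CC)=C2 | intermediate
15 | lithium C10=C11 enolate of the tricyclic Michael adduct (C8–C9 bond formed, C8 bears PhSO2) | C=C[C@]12C=C(O[Si](CC)(CC)CC)C(OC(=O)c3ccccc3)C(C)(C)[C@]13CC(S(=O)(=O)c1ccccc1)[C@H]2C(C)=C3[O-].[Li+] | intermediate (not isolated)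
16 | tetracyclic cage ketone: C11 ketone, C8–C9–C10 cyclopropane, C2=C3 triethylsilyl enol ether, C4 benzoate, C1 vinyl | C=C[C@]12C=C(O[Si](CC)(CC)CC)C(OC(=O)c3ccccc3)C(C)(C)[C@]13C[C@@H]1[C@H]2[C@]1(C)C3=O | intermediate
17 | tetracyclic C3,C11-diketone, C4 benzoate equatorial (cis to the C1 vinyl group) | C=C[C@]12CC(=O)[C@H](OC(=O)c3ccccc3)C(C)(C)[C@]13C[C@@H]1[C@H]2[C@]1(C)C3=O | intermediate
18 | 1,2,4-trioxolane (ozonide) of the C1 vinyl group of 17 | O4OC(OC4)[C@]12CC(=O)[C@H](OC(=O)c3ccccc3)C(C)(C)[C@]13C[C@@H]1[C@H]2[C@]1(C)C3=O | intermediate (not isolated)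
19 | C1 carbaldehyde (diketone, C4 benzoate) | O=C[C@]12CC(=O)[C@H](OC(=O)c3ccccc3)C(C)(C)[C@]13C[C@@H]1[C@H]2[C@]1(C)C3=O | intermediate (not isolated)
20 | tetraol: C1–CH2OH, C3-OH (axial, cis to CH2OH), C4-OH (equatorial, cis to C3-OH), C11-OH pointing toward C1 | OC[C@]12C[C@H](O)[C@H](O)C(C)(C)[C@]13C[C@@H]1[C@H]2[C@]1(C)[C@@H]3O | intermediate
21 | C1–CH2OAc, C4-OAc diacetate with free C3-OH and C11-OH (C11 as in 20) | CC(=O)OC[C@]12C[C@H](O)[C@H](OC(C)=O)C(C)(C)[C@]13C[C@@H]1[C@H]2[C@]1(C)[C@@H]3O | intermediate
22 | CNP0111873.1 | CC(=O)OC[C@]12C[C@H](O)[C@H](OC(C)=O)C(C)(C)[C@]13C[C@@H]1[C@H]2[C@]1(C)[C@H]3OC(C)=O | target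

**Step count and risks**

Total steps: 14. Longest linear sequence: 14 steps (from 1).

Steps most likely to fail:

Step 5. Enamine formation and aldol addition on the congested triketone may be slow, and the discrimination between the two ring carbonyls may erode, lowering the enantiomeric purity of 9. The fallback sets out from 6 and returns at 9; it replaces the aminocatalytic aldol by a reductive desymmetrisation. Borane reduction of one ring carbonyl of 6 catalysed by (R)-1-methyl-3,3-diphenyltetrahydro-1H,3H-pyrrolo[1,2-c][1,3,2]oxazaborole (BH3·SMe2, THF, −30 °C; hydride anti to the bulky side chain) should give the hydroxy ketone F1. Silylation (tBuMe2SiOSO2CF3, 2,6-lutidine) gives the silyl ether F2, and Wacker oxidation as in step 4 gives the methyl ketone F3. Pyrrolidine/AcOH in toluene at 80 °C then closes ring A on the single remaining ring ketone to give the enone F4. Bu4NF gives the hydroxy enone F5, and Dess–Martin periodinane oxidises it to 9.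

Step 10. The sequence may stop after the conjugate addition, because the hindered tertiary enolate expels sulfinate slowly and proton transfer can quench it. The fallback sets out from 14 and returns at 16; it keeps the sulfone as carbanion stabiliser and uses bromide as the leaving group. Conjugate addition alone (LiN(iPr)2, THF, −78 °C, AcOH quench) gives the tricyclic γ-sulfonyl ketone F6. Enolisation with LiN(SiMe3)2 and N-bromosuccinimide at −78 °C gives the C10 bromo ketone F7. LiN(iPr)2 in THF/DMPU then lets the C8 sulfonyl carbanion displace bromide to give the cyclopropyl sulfone F8. Reductive desulfonylation (Na/Hg, Na2HPO4, MeOH/THF, −20 °C) gives 16.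

Step 14. The delocalised cation may be captured at C8 or C9 (ring opening to norbornenyl acetates), the skeleton may rearrange, or facial selectivity at C11 may be incomplete. The fallback sets out from 20 and returns at 22; it corrects C11 by redox equilibration instead of ionisation. 2,2-Dimethoxypropane with pyridinium p-toluenesulfonate protects the cis C3/C4 diol as the acetonide F9. Al(OiPr)3 with a little acetone in refluxing toluene/iPrOH (Meerwein–Ponndorf–Verley/Oppenauer equilibration of the only free secondary alcohol) gives the less hindered C11 epimer F10. Aqueous AcOH at 40 °C gives the epimeric tetraol F11. Ac2O, pyridine and catalytic 4-(dimethylamino)pyridine at 0 to 25 °C acetylate the three accessible hydroxyls and leave the shielded C3-OH, giving 22.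

**Further compounds**

F1 | step 5 | (3S)-3-hydroxy-2-[(3E)-2-methylpent-3-en-2-yl]-2-[2-(phenylsulfonyl)ethyl]cyclopentan-1-one, OH cis to the methylpentenyl group | O=C1CC[C@H](O)[C@]1(CCS(=O)(=O)c1ccccc1)C(C)(C)/C=C/C
F2 | step 5 | tert-butyldimethylsilyl ether of F1 | O=C1CC[C@H](O[Si](C)(C)C(C)(C)C)[C@]1(CCS(=O)(=O)c1ccccc1)C(C)(C)/C=C/C
F3 | step 5 | 3-(tert-butyldimethylsilyloxy)-2-(2-methyl-4-oxopentan-2-yl)-2-[2-(phenylsulfonyl)ethyl]cyclopentan-1-one | O=C1CC[C@H](O[Si](C)(C)C(C)(C)C)[C@]1(CCS(=O)(=O)c1ccccc1)C(C)(C)CC(C)=O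
F4 | step 5 | 1-(tert-butyldimethylsilyloxy)-7,7-dimethyl-7a-[2-(phenylsulfonyl)ethyl]-1,2,3,6,7,7a-hexahydro-5H-inden-5-one | O=C1C=C2CC[C@H](O[Si](C)(C)C(C)(C)C)[C@]2(CCS(=O)(=O)c2ccccc2)C(C)(C)C1
F5 | step 5 | 1-hydroxy-7,7-dimethyl-7a-[2-(phenylsulfonyl)ethyl]-1,2,3,6,7,7a-hexahydro-5H-inden-5-one | O=C1C=C2CC[C@H](O)[C@]2(CCS(=O)(=O)c2ccccc2)C(C)(C)C1
F6 | step 10 | tricyclic γ-sulfonyl ketone (protonated form of 15; C8 and C10 epimers) | C=C[C@]12C=C(O[Si](CC)(CC)CC)C(OC(=O)c3ccccc3)C(C)(C)[C@]13CC(S(=O)(=O)c1ccccc1)[C@H]2C(C)C3=O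
F7 | step 10 | C10-bromo derivative of F6 | C=C[C@]12C=C(O[Si](CC)(CC)CC)C(OC(=O)c3ccccc3)C(C)(C)[C@]13CC(S(=O)(=O)c1ccccc1)[C@H]2C(C)(Br)C3=O
F8 | step 10 | C8-phenylsulfonyl derivative of 16 (cyclopropyl sulfone) | C=C[C@]12C=C(O[Si](CC)(CC)CC)C(OC(=O)c3ccccc3)C(C)(C)[C@]13C[C@]1(S(=O)(=O)c4ccccc4)[C@H]2[C@]1(C)C3=O
F9 | step 14 | C3,C4-O-isopropylidene derivative of 20 | OC[C@]12C[C@@H]4OC(C)(C)O[C@@H]4C(C)(C)[C@]13C[C@@H]1[C@H]2[C@]1(C)[C@@H]3O
F10 | step 14 | C11 epimer of F9 (C11-OH syn to C7) | OC[C@]12C[C@@H]4OC(C)(C)O[C@@H]4C(C)(C)[C@]13C[C@@H]1[C@H]2[C@]1(C)[C@H]3O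
F11 | step 14 | C11 epimer of 20 (C11-OH syn to C7) | OC[C@]12C[C@H](O)[C@H](O)C(C)(C)[C@]13C[C@@H]1[C@H]2[C@]1(C)[C@H]3O
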